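(The data were generated by integration for an exercise, and the scatter is random.)

The chain length in this flask is a ratio: the free monomer that the protic impurity leaves, over the initiator charged. The hunch of one free monomer lost per protic impurity stands up. At 40.0 h, the monomer found in neither column comes to 0.0384 M in green and 0.0426 M in grey on 0.040 M charged, and to 0.0780 M in violet on 0.080 M. So protic impurity acts as the limiting reagent of that loss.

| flask | free monomer | protic impurity | initiator | remark | time |
|---|---|---|---|---|---|
| green | 0.13 M | 0.040 M | 0.22 mM | run made earlier |  |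
| grey | 0.30 M | 0.040 M | 0.22 mM | run made earlier |  |
| violet | 0.20 M | 0.080 M | 0.22 mM | run made earlier |  |
| flask | 0.20 M | 0.0400 M | 0.22 mM |  | 40 h |

| run | time / h | monomer in chains / % | free monomer / % |
|---|---|---|---|
| green | 2.00 | 44.0 | 32.1 |
| green | 6.00 | 63.5 | 9.2 |
| green | 12.0 | 69.0 | 2.1 |
| green | 15.0 | 69.1 | 1.6 |
| green | 25.0 | 70.3 | 1.8 |
| green | 30.0 | 70.2 | 0.6 |
| green | 40.0 | 69.6 | 0.9 |
| grey | 2.00 | 48.2 | 40.0 |
| grey | 6.00 | 73.1 | 12.8 |
| grey | 12.0 | 81.5 | 5.3 |
| grey | 15.0 | 82.5 | 4.1 |
| grey | 25.0 | 84.3 | 2.3 |
| grey | 30.0 | 85.1 | 2.2 |
| grey | 40.0 | 84.3 | 1.5 |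
| violet | 4.00 | 50.0 | 12.4 |
| violet | 10.0 | 58.6 | 2.8 |
| violet | 20.0 | 59.8 | 1.0 |
| violet | 30.0 | 59.9 | 0 |
| violet | 40.0 | 60.2 | 0.8 |

(standard deviation of a reading: 0.5 percentage points)

- average number of monomer units in a chain (living and dead chains, two that joined counted as one) at 40 h
- part of the free monomer that has reacted at 40 h

- the average divides the monomer in chains by the number of chains, living and dead together; two radicals that join make one chain
- the numbers in the tables scatter with a standard deviation of 0.5 percentage points
- the earlier runs do not show the number of chains; that part of a forecast is a guess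

The runs show no chain count, so the next step is a guess. If each initiator gives two radicals and these join in pairs, chains equal the initiator charged. The quick number is then the units per initiator, ([free monomer] − [protic impurity])/[initiator] at the charge 727. Free monomer reads 0.9% in green and 1.5% in grey, and the flask's charge lies between theirs, so c should stand near 98.5%.

The forecast gives dp 550 and c 98.7%, with the words “I guess 0.2–0.4 mM chains”, and its dp lies below the 727 reckoned here. The flask gives dp 714 and c 98.4%.

    free monomer + initiating radical → growing radical + monomer in chains (k = 10900 M⁻¹ s⁻¹)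
    free monomer + growing radical → monomer in chains + growing radical, rate k2*[growing radical]*[free monomer] (k = 66000 M⁻¹ min⁻¹)
    protic impurity + free monomer → quenched substrate (k = 0.156 M⁻¹ min⁻¹)
    2 growing radical → dead chain (k = 1.20 × 10⁶ M⁻¹ s⁻¹)
    initiator → 2 initiating radical (k = 0.00381 min⁻¹)

At 1.51 h, free monomer in the flask has a half-life of 1.9 h by growth against 12 h by quenching, so growth is the faster. Yet by 4.00 h quenching has 96% of its turnover up to 40 h behind it, and the flask ends with 19.9% quenched substrate and 78.5% monomer in chains. The units per initiator, 727, stand a little above the flask's 714, with 2.20 × 10⁻⁴ M dead chains on 0.22 mM initiator charged. With 0.010 M protic impurity, the neighbour flask reckons to 864, and its computed dp is 843.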